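**Retrosynthetic overview**

1. Target 15 ⇐ ester 13 (2 MeMgBr): the C(CH3)2OH group is carried as CO2Me, which makes C-α the β-carbon of an acrylate.
2. 13 ⇐ alcohol 11 + chloro-acrylate 6 in one flask: O–C4(A) by alkoxide addition–elimination, then C3′–C-α by 6-exo radical closure. This closes the central dihydropyran ring P and sets C3′ and C-α from C4′.
3. Enabling feature: the oxygen of ring P sits on C4 of quinolinone A, the β-carbon of the N-methyl lactam enone (as its chloride an SNAr site), and C-α is 1,3 to the side-chain carbinol carbon. The cis C3′/C4′ fusion of ring P with pyran ring Q lets the C4′–O stereocentre dictate the other two.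
4. 11 ⇐ 10 ⇐ 9 (asymmetric transfer hydrogenation of the α-seleno pyranone; ring Q by acylation/oxa-Michael on 4); 6 ⇐ 5 ⇐ 4 (Vilsmeier, Wittig); 4 ⇐ 1.
5. Ring order: pyridone ring of 4 (serves both halves) → pyranone ring Q → ring P last.

Key step: step 8

Remark on the chemistry: unit A is the quinolinone that carries the hydroxyalkyl chain, unit B the pyrano[3,2-c]quinolinone. C-α is the CH bearing the chain; C2′, C3′, C4′ are C2, C3, C4 of the pyran ring Q of unit B; ring P is O–C4(A)=C3(A)–C-α–C3′–C4′. The target is C-α S, C3′ S, C4′ R (cis-fused, chain trans to C2′). The C3′ configuration of 11 is erased in step 8, so only its C4′ configuration matters. 2,3-Dimethoxy-N-methylaniline is assumed to be made rather than bought.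

**Route**

Step 1
Reactants: 1 2,3-dimethoxyaniline
Product: 3 2,3-dimethoxy-N-methylaniline, via N-(methoxymethyl)-2,3-dimethoxyaniline 2 (not isolated)
Conditions: (CH2O)n, NaOMe, MeOH, reflux; then NaBH4, reflux
Reagents that add atoms: paraformaldehyde (as formaldehyde), C=O
Why: Stepwise reductive amination in which the hemiaminal ether 2 is reduced through its iminium ion by NaBH4 should give the mono-N-methylaniline without over-alkylation.

Step 2
Reactants: 3 2,3-dimethoxy-N-methylaniline
Product: 4 4-hydroxy-7,8-dimethoxy-1-methylquinolin-2(1H)-one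
Conditions: bis(2,4,6-trichlorophenyl) malonate, Ph2O, 220 °C
Reagents that add atoms: bis(2,4,6-trichlorophenyl) malonate, O=C(CC(=O)Oc1c(Cl)cc(Cl)cc1Cl)Oc1c(Cl)cc(Cl)cc1Cl
Why: Thermal condensation with an active malonate (N-acylation, then intramolecular C-acylation, the standard 4-hydroxy-2-quinolone synthesis) can close only onto the single free ortho carbon of the aniline, which fixes the 7,8-dimethoxy pattern.

Step 3
Reactants: 4 4-hydroxy-7,8-dimethoxy-1-methylquinolin-2(1H)-one
Product: 5 4-chloro-7,8-dimethoxy-1-methyl-2-oxo-1,2-dihydroquinoline-3-carbaldehyde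
Conditions: POCl3, DMF, 60 °C; aq. NaOAc work-up
Reagents that add atoms: N,N-dimethylformamide, CN(C)C=O; phosphoryl chloride, O=P(Cl)(Cl)Cl; water, O
Why: Vilsmeier–Haack formylation at the nucleophilic C3 with concomitant chlorodehydroxylation at C4, as known for 4-hydroxy-2-quinolones and 4-hydroxycoumarins, turns C4 into a vinylogous acyl chloride.

Step 4
Reactants: 5 4-chloro-7,8-dimethoxy-1-methyl-2-oxo-1,2-dihydroquinoline-3-carbaldehyde
Product: 6 methyl (E)-3-(4-chloro-7,8-dimethoxy-1-methyl-2-oxo-1,2-dihydroquinolin-3-yl)prop-2-enoate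
Conditions: Ph3P=CHCO2Me, CH2Cl2, rt
Reagents that add atoms: methyl (triphenylphosphoranylidene)acetate, COC(=O)C=P(c1ccccc1)(c1ccccc1)c1ccccc1
Why: Wittig olefination with a stabilized ylide is E-selective and should attack the aldehyde in preference to the vinylogous acyl chloride.

Step 5
Reactants: 4 4-hydroxy-7,8-dimethoxy-1-methylquinolin-2(1H)-one; 7 3-methylbut-2-enoic acid
Product: 9 7,8-dimethoxy-2,2,6-trimethyl-2,3-dihydro-4H-pyrano[3,2-c]quinoline-4,5(6H)-dione, via 3-(3-methylbut-2-enoyl)quinolinone 8 (not isolated)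
Conditions: Eaton's reagent (P2O5/MeSO3H), 70 °C
Reagents that add atoms: none
Why: Friedel–Crafts C-acylation at C3 by the activated acid followed by 6-endo oxa-Michael closure of the 4-OH onto the β,β-dimethyl enone is the standard 2,2-dimethylchromanone annulation and should give the angular 2-quinolone.

Step 6
Reactants: 9 7,8-dimethoxy-2,2,6-trimethyl-2,3-dihydro-4H-pyrano[3,2-c]quinoline-4,5(6H)-dione
Product: 10 rac-7,8-dimethoxy-2,2,6-trimethyl-3-(phenylselanyl)-2,3-dihydro-4H-pyrano[3,2-c]quinoline-4,5(6H)-dione
Conditions: PhSeCl, EtOAc, rt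
Reagents that add atoms: benzeneselenenyl chloride, Cl[Se]c1ccccc1
Why: Acid-catalysed enolization is possible only toward C3, and trapping of the enol by PhSeCl (electrophilic α-selenenylation of a ketone) gives a racemic centre that is erased later.

Step 7
Reactants: 10 rac-7,8-dimethoxy-2,2,6-trimethyl-3-(phenylselanyl)-2,3-dihydro-4H-pyrano[3,2-c]quinoline-4,5(6H)-dione
Product: 11 (3S,4S)-4-hydroxy-7,8-dimethoxy-2,2,6-trimethyl-3-(phenylselanyl)-3,4-dihydro-2H-pyrano[3,2-c]quinolin-5(6H)-one
Conditions: RuCl[(R,R)-TsDPEN](p-cymene) (2 mol %), HCO2H/Et3N (5:2), DMF, 35 °C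
Reagents that add atoms: none
Why: Noyori–Ikariya asymmetric transfer hydrogenation of an aryl-type ketone with the (R,R)-catalyst should give the (R)-1-arylethanol-like arrangement at C4 (descriptor S here because of selenium), and with enol-mediated racemization of the α-seleno centre (dynamic kinetic resolution, as for 3-substituted chroman-4-ones) the cis alcohol is expected.

Step 8
Reactants: 11 (3S,4S)-4-hydroxy-7,8-dimethoxy-2,2,6-trimethyl-3-(phenylselanyl)-3,4-dihydro-2H-pyrano[3,2-c]quinolin-5(6H)-one; 6 methyl (E)-3-(4-chloro-7,8-dimethoxy-1-methyl-2-oxo-1,2-dihydroquinolin-3-yl)prop-2-enoate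
Product: 13 methyl ester of the cis-fused hexacycle (target skeleton carrying CH2CO2Me on C-α; C-α S; C3′ S; C4′ R), via aryl ether 12 (not isolated)
Conditions: KHMDS (1.0 equiv), THF, −40 → 0 °C; AcOH (0.1 equiv); then toluene, Bu3SnH/AIBN (slow addition), 85 °C
Reagents that add atoms: none
Why: The potassium alkoxide of 11 displaces chloride from C4 of 6 by addition–elimination (C4 is β to the lactam carbonyl and δ to the ester carbonyl, a doubly vinylogous acyl chloride) to give ether 12, after which Bu3Sn• abstracts the phenylselanyl group and the planar secondary C3′ radical adds to the acrylate β-carbon (C-α), the resulting α-ester radical taking hydrogen from Bu3SnH. The closest known reaction types are alkoxide SNAr on 4-chloro-2-quinolones and 4-chloro-3-formylcoumarins and the tin-hydride cyclization of 2-(aryloxy)alkyl radicals onto ortho-cinnamate acceptors that gives chroman-4-ylacetates. Ring P (O–C4(A)=C3(A)–C-α–C3′–C4′) closes in the 6-exo-trig mode with matched polarity (nucleophilic alkyl radical on the β-carbon of an electron-poor alkene). The C4′ centre of 11 is carried over unchanged because its C–O bond is never broken, and it controls both new centres: the aryloxy tether is held pseudoaxial by allylic strain with the C5 lactam carbonyl of unit B, so the C3′ radical can be reached only on the oxygen-bearing face (cis ring fusion), and the CH–CO2Me terminus of the acceptor turns away from the C2′ gem-dimethyl carbon, which places the acetate arm on C-α trans to C2′ as in the target. Because C3′ passes through a planar radical, both C3′ epimers of the selenide converge on one product. The step needs O-arylation to be complete before radicals are formed and cyclization to outrun reduction and β-loss of the quinolinyloxy group, which the staged one-flask protocol, the activated acceptor and slow addition of the stannane are meant to secure.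

Step 9
Reactants: 13 methyl ester of the cis-fused hexacycle
Product: 15 CNP0160874.2 (target; C-α S; C3′ S; C4′ R), via methyl ketone 14 (not isolated)
Conditions: MeMgBr (4 equiv), THF, 0 °C → rt; aq. NH4Cl
Reagents that add atoms: methylmagnesium bromide, C[Mg]Br
Why: Double Grignard addition to the methyl ester through ketone 14 should give the tertiary carbinol, since the vinylogous-carbamate lactam carbonyls are far less electrophilic and no stereocentre is touched.

**Compound list**

1 | 2,3-dimethoxyaniline | Nc1cccc(OC)c1OC | starting material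
2 | N-(methoxymethyl)-2,3-dimethoxyaniline | COCNc1cccc(OC)c1OC | intermediate
3 | 2,3-dimethoxy-N-methylaniline | CNc1cccc(OC)c1OC | intermediate
4 | 4-hydroxy-7,8-dimethoxy-1-methylquinolin-2(1H)-one | COc1ccc2c(O)cc(=O)n(C)c2c1OC | intermediate
5 | 4-chloro-7,8-dimethoxy-1-methyl-2-oxo-1,2-dihydroquinoline-3-carbaldehyde | COc1ccc2c(Cl)c(C=O)c(=O)n(C)c2c1OC | intermediate
6 | methyl (E)-3-(4-chloro-7,8-dimethoxy-1-methyl-2-oxo-1,2-dihydroquinolin-3-yl)prop-2-enoate | COC(=O)/C=C/c1c(Cl)c2ccc(OC)c(OC)c2n(C)c1=O | intermediate
7 | 3-methylbut-2-enoic acid | CC(C)=CC(=O)O | starting material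
8 | 4-hydroxy-7,8-dimethoxy-1-methyl-3-(3-methylbut-2-enoyl)quinolin-2(1H)-one | COc1ccc2c(O)c(C(=O)C=C(C)C)c(=O)n(C)c2c1OC | intermediate
9 | 7,8-dimethoxy-2,2,6-trimethyl-2,3-dihydro-4H-pyrano[3,2-c]quinoline-4,5(6H)-dione | COc1ccc2c3OC(C)(C)CC(=O)c3c(=O)n(C)c2c1OC | intermediate
10 | rac-7,8-dimethoxy-2,2,6-trimethyl-3-(phenylselanyl)-2,3-dihydro-4H-pyrano[3,2-c]quinoline-4,5(6H)-dione | COc1ccc2c3OC(C)(C)C([Se]c4ccccc4)C(=O)c3c(=O)n(C)c2c1OC | intermediate
11 | (3S,4S)-4-hydroxy-7,8-dimethoxy-2,2,6-trimethyl-3-(phenylselanyl)-3,4-dihydro-2H-pyrano[3,2-c]quinolin-5(6H)-one | COc1ccc2c3OC(C)(C)[C@@H]([Se]c4ccccc4)[C@@H](O)c3c(=O)n(C)c2c1OC | intermediate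
12 | methyl (E)-3-[4-{[(3S,4S)-7,8-dimethoxy-2,2,6-trimethyl-5-oxo-3-(phenylselanyl)-3,4,5,6-tetrahydro-2H-pyrano[3,2-c]quinolin-4-yl]oxy}-7,8-dimethoxy-1-methyl-2-oxo-1,2-dihydroquinolin-3-yl]prop-2-enoate | COc1ccc2c3OC(C)(C)[C@@H]([Se]c4ccccc4)[C@@H](Oc4c(/C=C/C(=O)OC)c(=O)n(C)c5c(OC)c(OC)ccc45)c3c(=O)n(C)c2c1OC | intermediate
13 | methyl ester of the cis-fused hexacycle: target skeleton with CH2CO2Me on C-α (C-α S, C3′ S, C4′ R) | COc1ccc2c3c(c(=O)n(C)c2c1OC)[C@@H](CC(=O)OC)[C@H]1[C@@H](O3)c2c(c3ccc(OC)c(OC)c3n(C)c2=O)OC1(C)C | intermediate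
14 | methyl ketone: target skeleton with CH2C(=O)CH3 on C-α (C-α S, C3′ S, C4′ R) | COc1ccc2c3c(c(=O)n(C)c2c1OC)[C@@H](CC(C)=O)[C@H]1[C@@H](O3)c2c(c3ccc(OC)c(OC)c3n(C)c2=O)OC1(C)C | intermediate
15 | CNP0160874.2 (C-α S, C3′ S, C4′ R) | COc1ccc2c3c(c(=O)n(C)c2c1OC)[C@@H](CC(C)(C)O)[C@H]1[C@@H](O3)c2c(c3ccc(OC)c(OC)c3n(C)c2=O)OC1(C)C | target

**Step count and risks**

Total steps: 9. Longest linear sequence: 7 (steps 1, 2, 5, 6, 7, 8, 9).

Steps most likely to fail:

1. Step 8. After selenium abstraction the C3′ radical may lose the quinolinyloxy group by β-fragmentation or be reduced before it cyclizes, or it may close with incomplete facial control at C-α. The hindered alkoxide may also add to the acrylate instead of displacing chloride. The fallback assembles ring P by a domino Knoevenagel/hetero-Diels–Alder reaction, which forms the O–C4′ and C-α–C3′ bonds instead. It sets out from 4. Condensation of 4 with 3-methylbut-2-enal (pyridine, 110 °C; Knoevenagel then oxa-6π closure) should give veprisine F1. A second portion of 4 and methyl 3,3-dimethoxypropanoate (TsOH cat., toluene, 80 °C) should generate the 3-alkylidene-quinoline-2,4-dione o-quinone methide F2 in the presence of F1. Its inverse-demand [4+2] addition to the chromene double bond should give the cis-fused ester as a racemate, 13 together with its mirror image ent-13 F3. Separation of the endo/exo isomers and preparative chiral SFC bring the sequence back to the route at 13.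

2. Step 7. Selenium may coordinate to and deactivate the ruthenium hydride, the C–Se bond may be cleaved reductively, or enantiofacial discrimination may be poor. The fallback replaces catalytic asymmetric reduction by substrate-controlled reduction and resolution. It sets out from 10. L-Selectride (THF, −78 °C) should deliver hydride anti to the phenylselanyl group and give the racemic cis alcohol, 11 together with ent-11 F4. Preparative chiral SFC returns to the route at 11.

3. Step 5. Acylation may stop at the enol ester, or ring closure may go through the lactam oxygen to the linear 4-quinolone isomer under the strongly acidic conditions. The fallback builds the pyranone by a Kabbe condensation under basic conditions. It sets out from 4. C3-acetylation (AcOH, polyphosphoric acid, 90 °C) should give 3-acetyl-4-hydroxy-7,8-dimethoxy-1-methylquinolin-2(1H)-one F5. Acetone and pyrrolidine (toluene, reflux) should form enone 8 in the flask by enamine aldol condensation, and the 4-oxido group should close it by oxa-Michael addition, returning to the route at 9.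

**Further compounds**

F1 | step 8 | veprisine (7,8-dimethoxy-2,2,6-trimethyl-2,6-dihydro-5H-pyrano[3,2-c]quinolin-5-one) | COc1ccc2c3OC(C)(C)C=Cc3c(=O)n(C)c2c1OC
F2 | step 8 | methyl 3-(7,8-dimethoxy-1-methyl-2,4-dioxo-1,4-dihydroquinolin-3(2H)-ylidene)propanoate (o-quinone methide) | COC(=O)CC=C1C(=O)c2ccc(OC)c(OC)c2N(C)C1=O
F3 | step 8 | ent-13 (C-α R, C3′ R, C4′ S) | COc1ccc2c3c(c(=O)n(C)c2c1OC)[C@H](CC(=O)OC)[C@@H]1[C@H](O3)c2c(c3ccc(OC)c(OC)c3n(C)c2=O)OC1(C)C
F4 | step 7 | ent-11, (3R,4R)-4-hydroxy-7,8-dimethoxy-2,2,6-trimethyl-3-(phenylselanyl)-3,4-dihydro-2H-pyrano[3,2-c]quinolin-5(6H)-one | COc1ccc2c3OC(C)(C)[C@H]([Se]c4ccccc4)[C@H](O)c3c(=O)n(C)c2c1OC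
F5 | step 5 | 3-acetyl-4-hydroxy-7,8-dimethoxy-1-methylquinolin-2(1H)-one | COc1ccc2c(O)c(C(C)=O)c(=O)n(C)c2c1OC
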